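## The problem

Compound 32 is a labdane of the normal series: rings A and B are trans-fused (5α-H, 10β-CH3), C4 and C10 are quaternary, and six contiguous stereocentres run round ring B from C5 to C10 (5S,6S,7S,8S,9R,10S). Ring B carries three oxygens in a row: an axial 6β-hydroxyl wedged between the syn-axial C19 and C20 methyl groups, an equatorial 7β-acetate, and a tertiary equatorial 8α-hydroxyl geminal to the axial C17 methyl. The 6,7-cis-diol therefore lies on the face that three axial methyl groups shield, where OsO4 will not go. C9 bears, equatorially, a (12E)-3-methylpenta-2,4-dienyl chain. Once the trans-decalin with its β-methyl groups exists, reagents arrive from the α face; this is useful for placing iodine or an epoxide oxygen but has to be inverted for the β-oxygens at C6 and C7, whereas C8, flanked by quaternary C10 through C9 and carrying its own methyl, is best set in the ring-forming event. Three groups are fragile: the terminal conjugated diene (electrophiles, oxidants, acid), the acetate beside a free cis-hydroxyl (acyl migration to O6 under base), and the tertiary 8-hydroxyl, which closes onto any carbonyl at C12. The enabling feature is that C5, C10, C9 and C8 are four contiguous stereocentres of ring B set around a C6–C7 unit that can be an alkene, while C1–C4 form a saturated tether from C10 to C5. This is the pattern left by a type 1 intramolecular Diels–Alder reaction of a C5=C6–C7=C8 diene with a C9=C10 dienophile, with the C8 oxygen as the donor of the diene and C11 as the activating carbonyl.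

## Retrosynthesis

**O7–acetyl and O8–silyl bonds (32 ⇒ 31 ⇒ 30).** The acetate is removed first. In triol 31 the three hydroxyls differ sharply: 7β is equatorial and secondary, 6β is axial between two syn-axial methyls, 8α is tertiary. One acylation is therefore asked to find O7, as is known for related 6β,7β,8α-oxygenated labdanes. Placing the acetate earlier would expose it to ylide and fluoride, both of which move acyl groups to O6. Triol 31 comes from silyl ether 30; the silyl group is kept until here because a free 8-hydroxyl would add to the C12 aldehyde 23 and, after olefination, to the enoate.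

**Side chain: C14=C15, C12=C13 and C11–C12 (30 ⇒ 29 ⇒ 28 ⇒ 27; 24 ⇒ 23 + 22 ⇒ 21 ⇒ 19 ⇒ 18).** The terminal alkene is cut to enal 29 (methylenation), the trisubstituted alkene to aldehyde 23 and the stabilised ylide 22, and the C11–C12 bond to the vinyl compound 19, itself the methylenation product of aldehyde 18. Attaching a five-carbon dienyl unit to C11 by substitution or cross-coupling was set aside because C11 sits on a carbon flanked by two quaternary centres. Hydroboration of 19 is preferred to a methoxymethylene Wittig/hydrolysis sequence because it keeps acid away from the tertiary allylic silyl ether. The ester 24 (not an enal) is carried through the ring oxidation, so the diene appears only after iodine has done its work. The forward reactions must give the (12E)-alkene and leave C9 untouched.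

**C6–O and C7–O bonds (27 ⇒ 24).** The cis-diol is traced to the C6=C7 alkene. OsO4 would add from the α face; the Woodward sequence puts iodine on the open α face and both oxygens on the β face through an acetoxonium ion. The precursor 24 has two fewer stereocentres and no ring oxygen except O8. The forward step must open the iodonium ion at C6 between two axial methyls and must ignore the electron-poor enoate.

**C5–C10 and C8–C9 bonds (18 ⇒ 17).** Both rings and four stereocentres are taken apart at once to the achiral trienal 17. Against the neighbouring cuts (ring B alone, or ring A alone) this one removes every stereocentre of the bicycle and leaves only alkene geometries to control: (2E) for the C9/C10 relationship, (8E,10Z) for C5 and C8. The forward reaction is asked for endo selectivity, for one enal face, and for reactivity from a β,β-disubstituted dienophile; the silyloxy donor and the gem-dimethyl tether are there to supply the last.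

**Enol ether and aldehyde oxidation level (17 ⇒ 16 ⇒ 15 ⇒ 14 ⇒ 13).** The O–Si bond is cut to the β,γ-unsaturated ketone 14, whose doubly activated C–H is the one a silyl triflate/amine pair removes. The aldehyde is carried as the ethyl ester through this step, because the same reagents convert enals into dienol ethers; it is then adjusted by reduction (16) and allylic oxidation (17). Ketone 14 is unmasked from dioxolane 13.

**C1–C10 bond and the trisubstituted alkene (13 ⇒ 10 + 11).** The (2E)-enoate is cut between C10 and C1 to the alkyl chloride 10 (through its Grignard reagent 12) and ethyl but-2-ynoate 11. A syn-carbocupration fixes the geometry mechanistically; a Horner–Wadsworth–Emmons reaction on the corresponding methyl ketone would give an E/Z mixture, and every per cent of (2Z)-isomer would become a C10 epimer after the cycloaddition.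

**C5=C6 bond and the two small fragments (10 ⇒ 5 + 9; 5 ⇒ 3 ⇒ 1 + 2; 9 ⇒ 8 ⇒ 6 + 7).** The (E)-alkene next to the quaternary carbon is cut to the non-enolisable aldehyde 5 and the tetrazolyl sulfone 9 (Julia–Kocienski). Aldehyde 5 comes from nitrile 3, the alkylation product of isobutyronitrile 1 with 1-bromo-3-chloropropane 2. Sulfone 9 comes from thiol 6 and bromo ketal 7 through sulfide 8. All four starting materials are commodity chemicals.

## Roads not taken

**Alternative 1:** The cut is C7–C8 and C9–C10 of ring B. Forward, the ring A 2-silyloxydiene A1 (C10=C5–C6(OSi)=C7) would add to methyl but-2-ynoate A2 (C8≡C9 carrying C17 and C11) to give the 6-silyloxy-5,8-diene ester A3.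
- Merits: the plan is convergent, ring A is used ready-made, and the bicycle would be reached in a handful of steps against eleven here. The regiochemistry is matched (the C6 donor sends the ester-bearing C9 to C10). O6 arrives at the right carbon as a masked ketone, which the chosen plan has to earn by a separate dihydroxylation.
- Weak points: the C5=C10 end of the diene is tetrasubstituted and twisted out of conjugation by the C4 methyls and C20, and it must form a quaternary carbon with a β-substituted alkynoate, so forcing conditions are likely. A3 holds a single stereocentre (C10), and catalyst control of alkynoate cycloadditions is far less developed than that of enals. C5, C8 and C9 then have to be set on a tetrasubstituted enoate and an enol ether, and O7 and O8 are still missing.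
- Comparison: alternative 1 is shorter to the decalin and better for O6. The chosen plan sets against this four stereocentres, O8 and C17 delivered in one step, where A3 would need a stereoselective operation for almost every ring B carbon.

**Alternative 2:** The cut is C4–C5 of ring A. Forward, acid would protonate the C3=C4 alkene of enol silyl ether A4 (ring B preformed, C9 and C10 already set), and the tertiary C4 cation would be captured at C5 to give the trans-decalin-6-one A5.
- Merits: a short cationic closure makes the most hindered bond of the skeleton. The trans fusion follows from a chair transition state and is correctable by epimerisation next to the ketone. The C6 ketone is a handle for the 6β-hydroxyl (hydride from the α face) and for oxidation at C7. A5 already holds C11–C12, so the homologation that costs the chosen plan three steps disappears.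
- Weak points: A5 lacks C17, O7 and O8. A methyl group and a tertiary alcohol must be brought to C8, two bonds from the only functional group, which means a long redox sequence. The vicinal C9/C10 pair (one quaternary) has to be made enantioselectively before the key step, which itself adds only C5. Protic acid also desilylates an enol ether faster than it protonates a trisubstituted alkene.
- Comparison: the key step of alternative 2 is probably more dependable than a cycloaddition at its limit, and it is better for the side-chain carbons. The chosen plan sets against this that C8, with its carbon, oxygen and configuration, is finished when the rings close, and that the absolute configuration comes from a catalyst and not from an extra asymmetric sequence.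

**Alternative 3:** The cut is C1–C10. Forward, the phenoxide of the hexasubstituted phenol A6 (O at C7, Cl at C6, the bromoalkyl chain on C5) would displace the primary bromide at C1 through its para carbon C10 and give the cross-conjugated dienone A7.
- Merits: the step is a simple base-mediated alkylation of a primary halide; O-alkylation is geometrically excluded and the ortho carbon is blocked by chlorine. All ring B carbons, O7, C17, C20 and C11–C12 are in place before the ring closes.
- Weak points: A6 is a fully substituted benzene whose regiocontrolled assembly is a project in itself. A7 has one stereocentre, to be set by an enantioselective dearomatisation next to a quaternary carbon. C5, C6, C7, C8 and C9 must then be created one by one on a flat dienone, guided only by the C10 methyl; this guides hydrogen to the α face at C5 and C9 but works against the β-oxygen at C6, and a vinyl chloride must become an axial alcohol.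
- Comparison: the ring closure is easier than the chosen cycloaddition and brings more of the oxygen pattern with it. The chosen plan sets against this a four-stereocentre step and a ring B that needs only one further stereochemical operation, the cis-hydroxylation.

Key step: step 11

Remarks before the steps:
- Labdane numbering is used for the bicyclic compounds; α/β refer to the normal series (5α-H, 9α-H, 10β-CH3).
- Steps 3 and 4 are a two-step branch to sulfone 9.
- Assumption: the catalyst is taken to follow the formyl C–H···O binding model of enals, on which the (R)-configured oxazaborolidine exposes the C9 si face of 17. Should the sense prove opposite, the (S)-configured catalyst is used and nothing else changes.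

## Route

Step 1
Reactants: 1 isobutyronitrile (2-methylpropanenitrile); 2 1-bromo-3-chloropropane
Product: 3 5-chloro-2,2-dimethylpentanenitrile
Conditions: LiN(i-Pr)2, THF, −78 °C; then 2, −78 °C → rt
Reagents that add atoms: none
Why: Deprotonation of the nitrile and SN2 alkylation at the more reactive C–Br end of 2 (nitrile α-alkylation) build the quaternary C4 with both methyl groups and keep the chloride for later metalation.

Step 2
Reactants: 3 5-chloro-2,2-dimethylpentanenitrile
Product: 5 5-chloro-2,2-dimethylpentanal, via aluminium aldiminate 4 (not isolated)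
Conditions: i-Bu2AlH (1.2 equiv), CH2Cl2, −78 → 0 °C; then 1 M HCl, 0 °C
Reagents that add atoms: water, O
Why: Partial reduction of a nitrile by i-Bu2AlH stops at the N-aluminio imine 4, which aqueous acid hydrolyses to the aldehyde; the product has no α-hydrogen and cannot enolise in the next step.

Step 3
Reactants: 6 1-phenyl-1H-tetrazole-5-thiol; 7 2-(2-bromoethyl)-2-methyl-1,3-dioxolane
Product: 8 5-{[2-(2-methyl-1,3-dioxolan-2-yl)ethyl]sulfanyl}-1-phenyl-1H-tetrazole
Conditions: K2CO3, DMF, rt → 50 °C
Reagents that add atoms: none
Why: S-Alkylation of the acidic heteroaryl thiol by a primary bromide (SN2); the dioxolane is inert to base.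

Step 4
Reactants: 8 5-{[2-(2-methyl-1,3-dioxolan-2-yl)ethyl]sulfanyl}-1-phenyl-1H-tetrazole
Product: 9 5-{[2-(2-methyl-1,3-dioxolan-2-yl)ethyl]sulfonyl}-1-phenyl-1H-tetrazole
Conditions: mCPBA (3 equiv), NaHCO3, CH2Cl2, 0 °C → rt
Reagents that add atoms: 3-chloroperoxybenzoic acid (mCPBA), OOC(=O)c1cccc(Cl)c1
Why: Peracid oxidation of the sulfide through the sulfoxide to the sulfone; the hydrogencarbonate buffer protects the ketal.

Step 5
Reactants: 9 5-{[2-(2-methyl-1,3-dioxolan-2-yl)ethyl]sulfonyl}-1-phenyl-1H-tetrazole; 5 5-chloro-2,2-dimethylpentanal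
Product: 10 2-[(2E)-7-chloro-4,4-dimethylhept-2-en-1-yl]-2-methyl-1,3-dioxolane
Conditions: KN(SiMe3)2, DME, −60 °C; then 5, −60 °C → rt
Reagents that add atoms: none
Why: Julia–Kocienski olefination (addition of the metalated sulfone, Smiles rearrangement, loss of SO2 and tetrazololate) forms C5=C6; a phenyltetrazolyl sulfone with a bulky α-quaternary aldehyde and a potassium counter-ion in DME should give the (E)-alkene, and the ketal oxygens are too far from the carbanion for β-elimination.

Step 6
Reactants: 10 2-[(2E)-7-chloro-4,4-dimethylhept-2-en-1-yl]-2-methyl-1,3-dioxolane; 11 ethyl but-2-ynoate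
Product: 13 ethyl (2E,8E)-3,7,7-trimethyl-10-(2-methyl-1,3-dioxolan-2-yl)deca-2,8-dienoate, via Grignard reagent 12 (not isolated)
Conditions: Mg, 1,2-dibromoethane (cat.), THF, reflux; then CuBr·SMe2 (1 equiv), THF, −40 °C; then 11, −78 °C; MeOH, −78 °C
Reagents that add atoms: none
Why: Transmetalation of 12 to monovalent copper and syn-carbocupration of the ynoate (conjugate addition of an organocopper reagent to an α,β-acetylenic ester) place the chain and the new C–Cu bond cis; protonation with retention at −78 °C therefore leaves the chain trans to the ester and the methyl cis to it, the (2E)-geometry that later puts C11 cis to C20.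

Step 7
Reactants: 13 ethyl (2E,8E)-3,7,7-trimethyl-10-(2-methyl-1,3-dioxolan-2-yl)deca-2,8-dienoate
Product: 14 ethyl (2E,8E)-3,7,7-trimethyl-11-oxododeca-2,8-dienoate
Conditions: pyridinium p-toluenesulfonate (0.3 equiv), acetone/H2O 10:1, 50 °C
Reagents that add atoms: water, O
Why: Mild acid-catalysed ketal hydrolysis (with transketalisation to acetone) frees the methyl ketone; the weak acid and short contact are chosen so that the β,γ-alkene does not drift into conjugation, and the crude ketone is used at once.

Step 8
Reactants: 14 ethyl (2E,8E)-3,7,7-trimethyl-11-oxododeca-2,8-dienoate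
Product: 15 ethyl (2E,8E,10Z)-11-{[tert-butyl(dimethyl)silyl]oxy}-3,7,7-trimethyldodeca-2,8,10-trienoate
Conditions: TBSOTf (1.3 equiv), Et3N (2.5 equiv), CH2Cl2, −78 → 0 °C
Reagents that add atoms: tert-butyldimethylsilyl trifluoromethanesulfonate (TBSOTf), CC(C)(C)[Si](C)(C)OS(=O)(=O)C(F)(F)F
Why: Soft enolisation (O-silylation, then amine deprotonation) removes the doubly activated hydrogen between alkene and carbonyl and gives the conjugated dienol ether; allylic strain between the vinyl group and the methyl favours the (10Z)-isomer with silyloxy cis to the diene chain, and the enoate is not enolised under these conditions.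

Step 9
Reactants: 15 ethyl (2E,8E,10Z)-11-{[tert-butyl(dimethyl)silyl]oxy}-3,7,7-trimethyldodeca-2,8,10-trienoate
Product: 16 (2E,8E,10Z)-11-{[tert-butyl(dimethyl)silyl]oxy}-3,7,7-trimethyldodeca-2,8,10-trien-1-ol
Conditions: i-Bu2AlH (2.3 equiv), CH2Cl2, −78 °C; aq. potassium sodium tartrate
Reagents that add atoms: none
Why: 1,2-Reduction of the enoate by i-Bu2AlH gives the allylic alcohol; silyl enol ethers tolerate the hydride and the neutral tartrate work-up.

Step 10
Reactants: 16 (2E,8E,10Z)-11-{[tert-butyl(dimethyl)silyl]oxy}-3,7,7-trimethyldodeca-2,8,10-trien-1-ol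
Product: 17 (2E,8E,10Z)-11-{[tert-butyl(dimethyl)silyl]oxy}-3,7,7-trimethyldodeca-2,8,10-trienal
Conditions: MnO2 (20 equiv), CH2Cl2, rt; filtration through Celite
Reagents that add atoms: none
Why: Allylic oxidation with MnO2 is neutral, does not isomerise the (2E)-alkene and should leave the acid-sensitive dienol ether intact; the trienal is used without chromatography.

Step 11
Reactants: 17 (2E,8E,10Z)-11-{[tert-butyl(dimethyl)silyl]oxy}-3,7,7-trimethyldodeca-2,8,10-trienal
Product: 18 (1R,2R,4aS,8aS)-2-{[tert-butyl(dimethyl)silyl]oxy}-2,5,5,8a-tetramethyl-1,2,4a,5,6,7,8,8a-octahydronaphthalene-1-carbaldehyde (8α-silyloxydrim-6-en-11-al)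
Conditions: (3aR)-1-(2-methylphenyl)-3,3-diphenyltetrahydro-1H,3H-pyrrolo[1,2-c][1,3,2]oxazaborole (25 mol%), HNTf2 (20 mol%), CH2Cl2 (0.02 M), −78 → −20 °C; Et3N quench
Reagents that add atoms: none
Why: The N-protonated oxazaborolidine binds the formyl oxygen of 17 (formyl C–H against the ring oxygen), lowers the enal LUMO, and the silyloxydiene adds across C9=C10 in a concerted but asynchronous [4+2] cycloaddition in which C5–C10 bonding (donor terminus to enal β-carbon) runs ahead of C8–C9. The closest known reaction type is the enantioselective type 1 intramolecular Diels–Alder reaction of (2E)-trienals catalysed by triflimide-activated oxazaborolidines, together with intermolecular additions of silyloxydienes under the same catalysts; the β,β-disubstituted dienophile and the fully substituted diene terminus are the new demands. Ring B (C5–C10) closes as the cyclohexene of the cycloaddition, and ring A (C1–C5, C10) closes through the four-carbon tether in a chair-like, 6-exo sense at the dienophile, a loop favoured by the C4 gem-dimethyl group. C9 and C10 are related by the (2E)-enal geometry, which keeps C11 and C20 cis (both β). C5 is set relative to C10 by the endo transition state (formyl group under the diene, tether anti), which gives the trans ring fusion with 5α-H. C8 is set by the (10Z)-enol ether: the inside silyloxy group ends cis to H5 (8α-O) and the outside methyl becomes the axial 8β-methyl. The absolute configuration comes from the catalyst, whose C-phenyl group covers the C9 re face so that C8 bonds to the si face. The step needs endo over exo selectivity and cycloaddition over Mukaiyama-type side reactions: Lewis-acid activation strengthens the endo preference, the only six-membered closure open to the dienol ether is C5 to C10 (attack on the formyl carbon would need an eight- or ten-membered ring), high dilution suppresses intermolecular aldol addition, and the excess of oxazaborolidine over HNTf2 leaves no free acid to desilylate the diene.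

Step 12
Reactants: 18 8α-silyloxydrim-6-en-11-al
Product: 19 8α-{[tert-butyl(dimethyl)silyl]oxy}-13,14,15,16-tetranorlabda-6,11-diene
Conditions: Ph3PCH3Br (2.5 equiv), KOt-Bu (2.3 equiv), THF, 0 °C; then 18, 0 °C → rt
Reagents that add atoms: methyltriphenylphosphonium bromide, C[P+](c1ccccc1)(c1ccccc1)c1ccccc1.[Br-]
Why: Wittig methylenation adds C12; addition of the unhindered ylide to the aldehyde is faster than enolisation, and the C9 substituent is already in its more stable equatorial position, so C9 should not epimerise.

Step 13
Reactants: 19 8α-{[tert-butyl(dimethyl)silyl]oxy}-13,14,15,16-tetranorlabda-6,11-diene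
Product: 21 8α-{[tert-butyl(dimethyl)silyl]oxy}-13,14,15,16-tetranorlabd-6-en-12-ol, via alkylborane 20 (not isolated)
Conditions: 9-BBN (2 equiv), THF, 0 °C → rt; then 3 M NaOH, 30% H2O2, 0 °C → rt
Reagents that add atoms: hydrogen peroxide, OO
Why: Anti-Markovnikov hydroboration–oxidation; the bulky borane takes the monosubstituted vinyl group and leaves the ring alkene, which is shielded on both faces, and C11 becomes the saturated CH2 of the target.

Step 14
Reactants: 21 8α-{[tert-butyl(dimethyl)silyl]oxy}-13,14,15,16-tetranorlabd-6-en-12-ol; 22 ethyl 2-(triphenyl-λ5-phosphanylidene)propanoate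
Product: 24 ethyl (12E)-8α-{[tert-butyl(dimethyl)silyl]oxy}-15-norlabda-6,12-dien-14-oate, via aldehyde 23 (not isolated)
Conditions: Dess–Martin periodinane (1.3 equiv), NaHCO3, CH2Cl2, 0 °C → rt; then 22 (3 equiv), rt → 40 °C
Reagents that add atoms: none
Why: One-pot oxidation and Wittig olefination with a stabilised, α-branched ylide, which gives the (E)-trisubstituted enoate (ester trans to the chain); the silyl group on O8 prevents lactol formation with the C12 aldehyde and oxa-Michael closure onto the enoate.

Step 15
Reactants: 24 ethyl (12E)-8α-{[tert-butyl(dimethyl)silyl]oxy}-15-norlabda-6,12-dien-14-oate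
Product: 27 ethyl (12E)-8α-{[tert-butyl(dimethyl)silyl]oxy}-6β,7β-dihydroxy-15-norlabd-12-en-14-oate, via iodo acetate 25 (not isolated), via hydroxy acetate 26 (not isolated)
Conditions: I2 (1.1 equiv), AgOAc (2.3 equiv), AcOH, rt, dark; then H2O/AcOH, 90 °C; filtration, evaporation; then K2CO3, EtOH, rt
Reagents that add atoms: silver acetate, CC(=O)[O-].[Ag+]
Why: Woodward cis-hydroxylation: iodine goes to the open α face, acetate opens the iodonium ion trans-diaxially at C6 from the β face (25), the ester carbonyl displaces the axial iodide with silver assistance to a β-fused acetoxonium ion, and water opens it to the cis-hydroxy acetate 26, so both oxygens end on the shielded β face (6S,7S). The electron-poor enoate is inert to the iodonium reagent, and ethanolysis removes the acetate without touching the ethyl ester.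

Step 16
Reactants: 27 ethyl (12E)-8α-{[tert-butyl(dimethyl)silyl]oxy}-6β,7β-dihydroxy-15-norlabd-12-en-14-oate
Product: 28 (12E)-8α-{[tert-butyl(dimethyl)silyl]oxy}-15-norlabd-12-ene-6β,7β,14-triol
Conditions: i-Bu2AlH (6 equiv), CH2Cl2, −78 → −20 °C; aq. potassium sodium tartrate
Reagents that add atoms: none
Why: 1,2-Reduction of the enoate to the allylic alcohol; the excess hydride allows for the two free hydroxyls, which are carried as aluminium alkoxides.

Step 17
Reactants: 28 (12E)-8α-{[tert-butyl(dimethyl)silyl]oxy}-15-norlabd-12-ene-6β,7β,14-triol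
Product: 29 (12E)-8α-{[tert-butyl(dimethyl)silyl]oxy}-6β,7β-dihydroxy-15-norlabd-12-en-14-al
Conditions: MnO2 (20 equiv), CH2Cl2, rt
Reagents that add atoms: none
Why: MnO2 oxidises only the allylic alcohol; the two hindered saturated secondary hydroxyls of ring B are left, so no diol protection is needed.

Step 18
Reactants: 29 (12E)-8α-{[tert-butyl(dimethyl)silyl]oxy}-6β,7β-dihydroxy-15-norlabd-12-en-14-al
Product: 30 (12E)-8α-{[tert-butyl(dimethyl)silyl]oxy}labda-12,14-diene-6β,7β-diol
Conditions: Ph3PCH3Br (5 equiv), KOt-Bu (4.8 equiv), THF, −78 → 0 °C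
Reagents that add atoms: methyltriphenylphosphonium bromide, C[P+](c1ccccc1)(c1ccccc1)c1ccccc1.[Br-]
Why: Wittig methylenation of the enal completes the (12E)-diene; excess ylide absorbs the two hydroxyl protons, and the 1,3-diequatorial relation of O7 and the C9 chain rules out intramolecular oxa-Michael addition.

Step 19
Reactants: 30 (12E)-8α-{[tert-butyl(dimethyl)silyl]oxy}labda-12,14-diene-6β,7β-diol
Product: 31 (12E)-labda-12,14-diene-6β,7β,8α-triol
Conditions: Bu4NF (3 equiv), THF, 50 °C
Reagents that add atoms: none
Why: Fluoride cleavage of the tertiary silyl ether (possibly by way of migration to the neighbouring O7 alkoxide) under conditions that do not harm the diene; it is placed before the acetylation so that no basic step follows the acetate.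

Step 20
Reactants: 31 (12E)-labda-12,14-diene-6β,7β,8α-triol
Product: 32 (12E)-6β,8α-dihydroxylabda-12,14-dien-7β-yl acetate, (1R,2S,3S,4S,4aS,8aS)-2,4-dihydroxy-2,5,5,8a-tetramethyl-1-[(2E)-3-methylpenta-2,4-dien-1-yl]decahydronaphthalen-3-yl acetate
Conditions: Ac2O (1.5 equiv), pyridine, 0 °C → rt
Reagents that add atoms: acetic anhydride, CC(=O)OC(C)=O
Why: Selective acylation of the only accessible hydroxyl: O7 is equatorial and secondary, O6 is axial between the C19 and C20 methyls, and O8 is tertiary; without an acyl-transfer catalyst and without strong base, neither over-acylation nor migration to O6 is expected.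

## Compound list

1 | isobutyronitrile (2-methylpropanenitrile) | CC(C)C#N | starting material
2 | 1-bromo-3-chloropropane | ClCCCBr | starting material
3 | 5-chloro-2,2-dimethylpentanenitrile | N#CC(C)(C)CCCCl | intermediate
4 | N-(diisobutylalumanyl)-5-chloro-2,2-dimethylpentan-1-imine (aluminium aldiminate) | CC(C)C[Al](CC(C)C)N=CC(C)(C)CCCCl | intermediate (not isolated)
5 | 5-chloro-2,2-dimethylpentanal | O=CC(C)(C)CCCCl | intermediate
6 | 1-phenyl-1H-tetrazole-5-thiol | Sc1nnnn1-c1ccccc1 | starting material
7 | 2-(2-bromoethyl)-2-methyl-1,3-dioxolane | CC1(CCBr)OCCO1 | starting material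
8 | 5-{[2-(2-methyl-1,3-dioxolan-2-yl)ethyl]sulfanyl}-1-phenyl-1H-tetrazole | CC1(CCSc2nnnn2-c2ccccc2)OCCO1 | intermediate
9 | 5-{[2-(2-methyl-1,3-dioxolan-2-yl)ethyl]sulfonyl}-1-phenyl-1H-tetrazole | CC1(CCS(=O)(=O)c2nnnn2-c2ccccc2)OCCO1 | intermediate
10 | 2-[(2E)-7-chloro-4,4-dimethylhept-2-en-1-yl]-2-methyl-1,3-dioxolane | ClCCCC(C)(C)/C=C/CC1(C)OCCO1 | intermediate
11 | ethyl but-2-ynoate | CC#CC(=O)OCC | starting material
12 | [(5E)-4,4-dimethyl-7-(2-methyl-1,3-dioxolan-2-yl)hept-5-en-1-yl]magnesium chloride (Grignard reagent) | Cl[Mg]CCCC(C)(C)/C=C/CC1(C)OCCO1 | intermediate (not isolated)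
13 | ethyl (2E,8E)-3,7,7-trimethyl-10-(2-methyl-1,3-dioxolan-2-yl)deca-2,8-dienoate | CCOC(=O)/C=C(\C)CCCC(C)(C)/C=C/CC1(C)OCCO1 | intermediate
14 | ethyl (2E,8E)-3,7,7-trimethyl-11-oxododeca-2,8-dienoate | CCOC(=O)/C=C(\C)CCCC(C)(C)/C=C/CC(C)=O | intermediate
15 | ethyl (2E,8E,10Z)-11-{[tert-butyl(dimethyl)silyl]oxy}-3,7,7-trimethyldodeca-2,8,10-trienoate | CCOC(=O)/C=C(\C)CCCC(C)(C)/C=C/C=C(C)\O[Si](C)(C)C(C)(C)C | intermediate
16 | (2E,8E,10Z)-11-{[tert-butyl(dimethyl)silyl]oxy}-3,7,7-trimethyldodeca-2,8,10-trien-1-ol | OC/C=C(\C)CCCC(C)(C)/C=C/C=C(C)\O[Si](C)(C)C(C)(C)C | intermediate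
17 | (2E,8E,10Z)-11-{[tert-butyl(dimethyl)silyl]oxy}-3,7,7-trimethyldodeca-2,8,10-trienal | O=C/C=C(\C)CCCC(C)(C)/C=C/C=C(C)\O[Si](C)(C)C(C)(C)C | intermediate (precursor of the key step)
18 | (1R,2R,4aS,8aS)-2-{[tert-butyl(dimethyl)silyl]oxy}-2,5,5,8a-tetramethyl-1,2,4a,5,6,7,8,8a-octahydronaphthalene-1-carbaldehyde (8α-silyloxydrim-6-en-11-al) | O=C[C@H]1[C@](C)(O[Si](C)(C)C(C)(C)C)C=C[C@H]2C(C)(C)CCC[C@@]21C | intermediate (product of the key step)
19 | 8α-{[tert-butyl(dimethyl)silyl]oxy}-13,14,15,16-tetranorlabda-6,11-diene; tert-butyl{[(1R,2R,4aS,8aS)-1-ethenyl-2,5,5,8a-tetramethyl-1,2,4a,5,6,7,8,8a-octahydronaphthalen-2-yl]oxy}dimethylsilane | C=C[C@H]1[C@](C)(O[Si](C)(C)C(C)(C)C)C=C[C@H]2C(C)(C)CCC[C@@]21C | intermediate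
20 | 12-(9-borabicyclo[3.3.1]nonan-9-yl)-8α-{[tert-butyl(dimethyl)silyl]oxy}-13,14,15,16-tetranorlabd-6-ene (alkylborane) | C1CCC2CCCC1B2CC[C@H]1[C@](C)(O[Si](C)(C)C(C)(C)C)C=C[C@H]2C(C)(C)CCC[C@@]21C | intermediate (not isolated)
21 | 8α-{[tert-butyl(dimethyl)silyl]oxy}-13,14,15,16-tetranorlabd-6-en-12-ol; 2-[(1R,2R,4aS,8aS)-2-silyloxy-2,5,5,8a-tetramethyl-1,2,4a,5,6,7,8,8a-octahydronaphthalen-1-yl]ethan-1-ol | OCC[C@H]1[C@](C)(O[Si](C)(C)C(C)(C)C)C=C[C@H]2C(C)(C)CCC[C@@]21C | intermediate
22 | ethyl 2-(triphenyl-λ5-phosphanylidene)propanoate | CCOC(=O)C(C)=P(c1ccccc1)(c1ccccc1)c1ccccc1 | starting material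
23 | 8α-{[tert-butyl(dimethyl)silyl]oxy}-13,14,15,16-tetranorlabd-6-en-12-al | O=CC[C@H]1[C@](C)(O[Si](C)(C)C(C)(C)C)C=C[C@H]2C(C)(C)CCC[C@@]21C | intermediate (not isolated)
24 | ethyl (12E)-8α-{[tert-butyl(dimethyl)silyl]oxy}-15-norlabda-6,12-dien-14-oate | CCOC(=O)/C(C)=C/C[C@H]1[C@](C)(O[Si](C)(C)C(C)(C)C)C=C[C@H]2C(C)(C)CCC[C@@]21C | intermediate
25 | ethyl (12E)-6β-acetoxy-8α-{[tert-butyl(dimethyl)silyl]oxy}-7α-iodo-15-norlabd-12-en-14-oate (iodo acetate) | CCOC(=O)/C(C)=C/C[C@H]1[C@](C)(O[Si](C)(C)C(C)(C)C)[C@H](I)[C@@H](OC(C)=O)[C@H]2C(C)(C)CCC[C@@]21C | intermediate (not isolated)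
26 | ethyl (12E)-6β-acetoxy-8α-{[tert-butyl(dimethyl)silyl]oxy}-7β-hydroxy-15-norlabd-12-en-14-oate (hydroxy acetate) | CCOC(=O)/C(C)=C/C[C@H]1[C@](C)(O[Si](C)(C)C(C)(C)C)[C@@H](O)[C@@H](OC(C)=O)[C@H]2C(C)(C)CCC[C@@]21C | intermediate (not isolated)
27 | ethyl (12E)-8α-{[tert-butyl(dimethyl)silyl]oxy}-6β,7β-dihydroxy-15-norlabd-12-en-14-oate (5S,6S,7S,8S,9R,10S) | CCOC(=O)/C(C)=C/C[C@H]1[C@](C)(O[Si](C)(C)C(C)(C)C)[C@@H](O)[C@@H](O)[C@H]2C(C)(C)CCC[C@@]21C | intermediate
28 | (12E)-8α-{[tert-butyl(dimethyl)silyl]oxy}-15-norlabd-12-ene-6β,7β,14-triol | OC/C(C)=C/C[C@H]1[C@](C)(O[Si](C)(C)C(C)(C)C)[C@@H](O)[C@@H](O)[C@H]2C(C)(C)CCC[C@@]21C | intermediate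
29 | (12E)-8α-{[tert-butyl(dimethyl)silyl]oxy}-6β,7β-dihydroxy-15-norlabd-12-en-14-al | O=C/C(C)=C/C[C@H]1[C@](C)(O[Si](C)(C)C(C)(C)C)[C@@H](O)[C@@H](O)[C@H]2C(C)(C)CCC[C@@]21C | intermediate
30 | (12E)-8α-{[tert-butyl(dimethyl)silyl]oxy}labda-12,14-diene-6β,7β-diol | C=C/C(C)=C/C[C@H]1[C@](C)(O[Si](C)(C)C(C)(C)C)[C@@H](O)[C@@H](O)[C@H]2C(C)(C)CCC[C@@]21C | intermediate
31 | (12E)-labda-12,14-diene-6β,7β,8α-triol (5S,6S,7S,8S,9R,10S) | C=C/C(C)=C/C[C@H]1[C@](C)(O)[C@@H](O)[C@@H](O)[C@H]2C(C)(C)CCC[C@@]21C | intermediate
32 | (12E)-6β,8α-dihydroxylabda-12,14-dien-7β-yl acetate; (1R,2S,3S,4S,4aS,8aS)-2,4-dihydroxy-2,5,5,8a-tetramethyl-1-[(2E)-3-methylpenta-2,4-dien-1-yl]decahydronaphthalen-3-yl acetate | C=C/C(C)=C/C[C@H]1[C@](C)(O)[C@@H](OC(C)=O)[C@@H](O)[C@H]2C(C)(C)CCC[C@@]21C | target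

## Step count and least certain steps

Total: 20 steps. Longest linear sequence: 18 steps (steps 1, 2 and 5–20, from isobutyronitrile); steps 3 and 4 are the branch to sulfone 9.

**Step 11 (key step).** The most likely failure is a cycloaddition too slow at temperatures where the catalyst stays selective. A β,β-disubstituted enal binds and reacts sluggishly, and the diene terminus at C8 is fully substituted with one group forced inside. Protodesilylation of the dienol ether, or a stepwise Mukaiyama–Michael closure with silyl transfer (ring A closed, ring B open), could then take over. Two further risks are erosion of the endo preference, because the C20 methyl must also sit under the diene, and incomplete face selection for this untested substitution pattern.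

Fallback (auxiliary control in place of catalyst control), from 13 back to 18. Saponification of 13 (LiOH, aqueous THF/MeOH) would give (2E,8E)-3,7,7-trimethyl-10-(2-methyl-1,3-dioxolan-2-yl)deca-2,8-dienoic acid F1. Pivaloyl chloride and Et3N would convert it into the mixed pivalic anhydride F2, which would acylate lithiated (S)-4-benzyl-1,3-oxazolidin-2-one to the N-enoyl oxazolidinone F3. Ketal hydrolysis as in step 7 would give the keto imide F4, and silylation as in step 8 the silyloxydiene imide F5. Me2AlCl (1.4 equiv, CH2Cl2, −30 °C) would chelate both imide carbonyls into a cationic s-cis dienophile, far more electrophilic than the enal, whose benzyl group covers the C9 re face; endo cycloaddition on the si face would give the cycloadduct imide F6. LiBH4 (THF, one equivalent of water) would release the auxiliary and the primary alcohol 8α-{[tert-butyl(dimethyl)silyl]oxy}drim-6-en-11-ol F7, and oxidation (SO3·pyridine, DMSO, i-Pr2NEt) would return 18.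

**Step 15.** Opening of the α-iodonium ion at C6 requires acetate to enter axially between the C19 and C20 methyls. If this is slow, the reversible iodonium ion may find other outlets: attack at the enoate, ionisation or loss of the tertiary silyl ether in hot aqueous acetic acid, or skeletal rearrangement. The second displacement at C7 is neopentyl-like, and its sluggishness could stall the sequence at the iodo acetate.

Fallback (epoxide opening and inversion at C7 in place of the iodonium/acetoxonium sequence), from 24 back to 27. mCPBA/NaHCO3 would epoxidise C6=C7 from the open α face, the enoate being inert, to give ethyl (12E)-8α-{[tert-butyl(dimethyl)silyl]oxy}-6α,7α-epoxy-15-norlabd-12-en-14-oate F8. Dilute HClO4 in aqueous THF would open it trans-diaxially at C6 to the 6β,7α-diol F9. One equivalent of Dess–Martin periodinane would oxidise the accessible axial 7α-hydroxyl, the 6β-hydroxyl being buried, to the 6β-hydroxy-7-ketone F10. NaBH4 (MeOH, −20 °C) would deliver hydride from the α face, the β face being closed by the axial C17 methyl, and give 27.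

**Step 6.** The geometry can be lost if the alkenylcopper adduct equilibrates through its allenoate form before protonation (insufficient cooling, slow quench); any (2Z)-ester becomes a C10 epimer after step 11. Formation of 12 from a primary chloride may also be accompanied by Wurtz coupling, or by radical 5-exo closure onto the nearby alkene at the metal surface.

Fallback (ketone olefination in place of carbocupration), from 10 through 12 back to 13. The Grignard reagent 12 would be acylated with N-methoxy-N-methylacetamide to (7E)-6,6-dimethyl-9-(2-methyl-1,3-dioxolan-2-yl)non-7-en-2-one F11. A Horner–Wadsworth–Emmons reaction with triethyl phosphonoacetate (NaH, THF, reflux) would give 13 together with its (2Z)-isomer, which would have to be removed by chromatography before step 7.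

**Step 20.** Discrimination between O7 and O6 rests on steric shielding alone. Slow acylation of the 7-hydroxyl (it is flanked by the quaternary C8) could invite forcing, and with it diacetate formation or base-mediated migration of the acetyl group to O6.

Fallback (tin-mediated regiocontrol in place of steric discrimination), from 31 to 32. Bu2SnO (MeOH, reflux) would give the 6,7-O-dibutylstannylene acetal F12, in which the equatorial oxygen O7 is the more nucleophilic. Acetyl chloride (1 equiv, CH2Cl2, 0 °C) would then acylate O7 and give 32 after aqueous NaHCO3 work-up.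

## Further compounds

F1 | step 11 | (2E,8E)-3,7,7-trimethyl-10-(2-methyl-1,3-dioxolan-2-yl)deca-2,8-dienoic acid | OC(=O)/C=C(\C)CCCC(C)(C)/C=C/CC1(C)OCCO1
F2 | step 11 | mixed pivalic anhydride of F1 | CC(C)(C)C(=O)OC(=O)/C=C(\C)CCCC(C)(C)/C=C/CC1(C)OCCO1
F3 | step 11 | (4S)-4-benzyl-3-[(2E,8E)-3,7,7-trimethyl-10-(2-methyl-1,3-dioxolan-2-yl)deca-2,8-dienoyl]-1,3-oxazolidin-2-one | O=C(/C=C(\C)CCCC(C)(C)/C=C/CC1(C)OCCO1)N1[C@@H](Cc2ccccc2)COC1=O
F4 | step 11 | (4S)-4-benzyl-3-[(2E,8E)-3,7,7-trimethyl-11-oxododeca-2,8-dienoyl]-1,3-oxazolidin-2-one (keto imide) | O=C(/C=C(\C)CCCC(C)(C)/C=C/CC(C)=O)N1[C@@H](Cc2ccccc2)COC1=O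
F5 | step 11 | (4S)-4-benzyl-3-[(2E,8E,10Z)-11-{[tert-butyl(dimethyl)silyl]oxy}-3,7,7-trimethyldodeca-2,8,10-trienoyl]-1,3-oxazolidin-2-one (silyloxydiene imide) | O=C(/C=C(\C)CCCC(C)(C)/C=C/C=C(C)\O[Si](C)(C)C(C)(C)C)N1[C@@H](Cc2ccccc2)COC1=O
F6 | step 11 | (4S)-4-benzyl-3-{[(1R,2R,4aS,8aS)-2-{[tert-butyl(dimethyl)silyl]oxy}-2,5,5,8a-tetramethyl-1,2,4a,5,6,7,8,8a-octahydronaphthalen-1-yl]carbonyl}-1,3-oxazolidin-2-one (cycloadduct imide) | O=C([C@H]1[C@](C)(O[Si](C)(C)C(C)(C)C)C=C[C@H]2C(C)(C)CCC[C@@]21C)N1[C@@H](Cc2ccccc2)COC1=O
F7 | step 11 | 8α-{[tert-butyl(dimethyl)silyl]oxy}drim-6-en-11-ol | OC[C@H]1[C@](C)(O[Si](C)(C)C(C)(C)C)C=C[C@H]2C(C)(C)CCC[C@@]21C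
F8 | step 15 | ethyl (12E)-8α-{[tert-butyl(dimethyl)silyl]oxy}-6α,7α-epoxy-15-norlabd-12-en-14-oate | CCOC(=O)/C(C)=C/C[C@H]1[C@](C)(O[Si](C)(C)C(C)(C)C)[C@@H]3O[C@@H]3[C@H]2C(C)(C)CCC[C@@]21C
F9 | step 15 | ethyl (12E)-8α-{[tert-butyl(dimethyl)silyl]oxy}-6β,7α-dihydroxy-15-norlabd-12-en-14-oate | CCOC(=O)/C(C)=C/C[C@H]1[C@](C)(O[Si](C)(C)C(C)(C)C)[C@H](O)[C@@H](O)[C@H]2C(C)(C)CCC[C@@]21C
F10 | step 15 | ethyl (12E)-8α-{[tert-butyl(dimethyl)silyl]oxy}-6β-hydroxy-7-oxo-15-norlabd-12-en-14-oate | CCOC(=O)/C(C)=C/C[C@H]1[C@](C)(O[Si](C)(C)C(C)(C)C)C(=O)[C@@H](O)[C@H]2C(C)(C)CCC[C@@]21C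
F11 | step 6 | (7E)-6,6-dimethyl-9-(2-methyl-1,3-dioxolan-2-yl)non-7-en-2-one | CC(=O)CCCC(C)(C)/C=C/CC1(C)OCCO1
F12 | step 20 | 6β,7β-O-(dibutylstannylene) acetal of (12E)-labda-12,14-diene-6β,7β,8α-triol | C=C/C(C)=C/C[C@H]1[C@](C)(O)[C@H]3O[Sn](CCCC)(CCCC)O[C@H]3[C@H]2C(C)(C)CCC[C@@]21C
A1 | alternative 1 | tert-butyl(dimethyl){[1-(2,6,6-trimethylcyclohex-1-en-1-yl)ethenyl]oxy}silane | C=C(O[Si](C)(C)C(C)(C)C)C1=C(C)CCCC1(C)C
A2 | alternative 1 | methyl but-2-ynoate | CC#CC(=O)OC
A3 | alternative 1 | methyl (8aS)-4-{[tert-butyl(dimethyl)silyl]oxy}-2,5,5,8a-tetramethyl-3,5,6,7,8,8a-hexahydronaphthalene-1-carboxylate (6-silyloxy-5,8-diene C11 ester) | COC(=O)C1=C(C)CC(O[Si](C)(C)C(C)(C)C)=C2C(C)(C)CCC[C@@]21C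
A4 | alternative 2 | ring B enol trimethylsilyl ether (C5=C6) bearing the 9α-H 2-silyloxyethyl chain, the 10β-methyl and the 4-methylpent-3-enyl chain on C10 | CC(C)(C)[Si](C)(C)OCC[C@H]1CCC(O[Si](C)(C)C)=C[C@]1(C)CCC=C(C)C
A5 | alternative 2 | trans-fused 9-(2-silyloxyethyl)-4,4,10-trimethyldecalin-6-one (5α-H, 9α-H, 10β-CH3) | CC(C)(C)[Si](C)(C)OCC[C@H]1CCC(=O)[C@H]2C(C)(C)CCC[C@@]21C
A6 | alternative 3 | 3-(5-bromo-2-methylpentan-2-yl)-5-(2-{[tert-butyl(dimethyl)silyl]oxy}ethyl)-2-chloro-4,6-dimethylphenol | CC(C)(C)[Si](C)(C)OCCc1c(C)c(O)c(Cl)c(C(C)(C)CCCBr)c1C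
A7 | alternative 3 | 6-chloro-5,8-dien-7-one with 10β-methyl (cross-conjugated dienone) | CC(C)(C)[Si](C)(C)OCCC1=C(C)C(=O)C(Cl)=C2C(C)(C)CCC[C@@]21C
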